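**Plan**
- Cuts, in retrosynthetic order: the C6 ketone and both esters; the oxepane bond O–C3 together with the C4 hydroxyl (7‑exo opening of a C3/C4 epoxide by the C16 hydroxyl); the nine‑membered ring at C5–C6 (retro‑Claisen, re‑forming O–C3 of a seven‑membered enol ether); O–C3 of a lactone (retro‑Baeyer–Villiger) and the C3 vinyl group; the cyclohexane at C1–C14 and C12–C13 (retro‑Diels–Alder).
- Enabling feature: in the oxonane (O, C2–C9) C7 is sp2 and C3 carries O and CH3, with C4–C5–C6 between them. Read as C7=O / C3=C4 this is the γ,δ‑unsaturated ketone of an allyl vinyl ether C6=C7–O–C3–C4=C5, whose C7–O–C3 link closes a seven‑membered 1,4‑dioxepane (O, C7, C8, C9, O, C2, C3) on the oxolane.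
- Forward order: meso 8‑oxabicyclo[3.2.1]octenone (oxolane = dearomatised furan) → C3 methyl → C10 ketone → diene → Diels–Alder cyclohexane → C3 quaternary (methyl, vinyl) → lactone (6→7) → enol ether → Claisen (7→9) → C7 methylene → epoxide → oxepane → esters → C6 ketone.
- Stereochemistry: C2/C9 from enantioselective deprotonation of the meso ketone; C1 from exo Diels–Alder; C10, C12, C14 by equilibration; C11 by L‑Selectride; C15 by A(1,3)‑controlled hydroboration; C3/C4 from the Z‑alkene of the Claisen product, face‑selective epoxidation and SN2 opening with inversion at C3.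

Key step: step 20

Numbering remark: asbestinin numbering is used for every intermediate. O bridges C2 and C9; C1/C10 are the ring fusion; C3–C8 are the six oxonane carbons (C7 is the carbonyl carbon of 1); C11–C14 complete the cyclohexane; C15–C17 are the side chain on C14; C18 is on C3, C19 on C7, C20 on C12. In the bicyclo[3.2.1] intermediates exo means anti to the C3–C7–C8 bridge, and axial on C3 means syn to the ring oxygen.

Assumptions: 1 and the cis enol ether 10 are taken as commercial. The antipodes written for the lithium amide (step 1) and the borane (step 3) are those expected to give the drawn series (for the borane by analogy with cis‑alkenes and norbornene); the mirror‑image reagent would be used if the sense proved opposite.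

**Step 1**
Reactants: 1 8‑oxabicyclo[3.2.1]oct‑6‑en‑3‑one
Product: 3 3‑methyl ketone (methyl axial), via lithium enolate 2 (not isolated)
Conditions: (S,S)‑bis(1‑phenylethyl)amine, n‑BuLi, LiCl, THF, −78 °C; then MeI, DMPU, −78 → −40 °C
Reagents that add atoms: iodomethane, CI
Why: Enantioselective deprotonation of a meso ketone by a chiral lithium amide removes one of the two enantiotopic axial α‑hydrogens, which fixes the absolute configuration at C2 and C9 and marks C3; the enolate is methylated from the exo face.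

**Step 2**
Reactants: 3 3‑methyl ketone
Product: 4 C7 ethylene ketal, methyl equatorial
Conditions: HOCH2CH2OH, p‑TsOH (cat.), benzene, reflux, Dean–Stark
Reagents that add atoms: ethylene glycol, OCCO
Why: Acid‑catalysed ketalisation masks C7 for the next ten steps; the C3 methyl should equilibrate to the equatorial epimer through the enol, which is of no consequence because C3 is planarised again in step 15.

**Step 3**
Reactants: 4 C7 ketal
Product: 6 C10 exo‑alcohol, via C10 bis(isopinocampheyl)borane 5 (not isolated)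
Conditions: (+)‑Ipc2BH, THF, −25 °C; then NaOH, H2O2, 0 °C
Reagents that add atoms: hydrogen peroxide, OO
Why: Asymmetric hydroboration–oxidation: boron adds to the exo face of the bridged 2,5‑dihydrofuran, and the chiral borane should distinguish the two pseudo‑enantiotopic alkene carbons as it does in meso cis‑alkenes, placing oxygen on C10; the minor enantiomer of 4 should end as the regioisomeric alcohol and be removed.

**Step 4**
Reactants: 6 C10 exo‑alcohol
Product: 7 C10 ketone
Conditions: Dess–Martin periodinane, NaHCO3, CH2Cl2, 0 °C → rt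
Reagents that add atoms: none
Why: Dess–Martin oxidation of a secondary alcohol; the adjacent C9 is a bridgehead and cannot epimerise.

**Step 5**
Reactants: 7 C10 ketone
Product: 9 C10 enol triflate (C1=C10), via potassium enolate 8 (not isolated)
Conditions: KHMDS, THF, −78 °C; then PhNTf2, −78 → 0 °C
Reagents that add atoms: N‑phenylbis(trifluoromethanesulfonimide), O=S(=O)(N(c1ccccc1)S(=O)(=O)C(F)(F)F)C(F)(F)F
Why: Enolisation can only go toward C1 because C9 is a bridgehead, so O‑triflation of the enolate gives a single vinyl triflate.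

**Step 6**
Reactants: 10 (Z)‑1‑ethoxyprop‑1‑ene
Product: 12 tributyl[(E)‑1‑ethoxyprop‑1‑en‑1‑yl]stannane, via (Z)‑1‑ethoxy‑1‑lithioprop‑1‑ene 11 (not isolated)
Conditions: t‑BuLi, THF, −78 → −10 °C; then Bu3SnCl, −78 °C → rt
Reagents that add atoms: tributyltin chloride, CCCC[Sn](Cl)(CCCC)CCCC
Why: Oxygen‑directed α‑vinylic lithiation of a cis enol ether followed by stannylation with retention, so the methyl stays cis to the ethoxy group.

**Step 7**
Reactants: 9 C10 enol triflate; 12 tributyl[(E)‑1‑ethoxyprop‑1‑en‑1‑yl]stannane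
Product: 13 diene C1=C10–C11(OEt)=C12H–CH3
Conditions: Pd(PPh3)4 (5 mol %), LiCl, THF, 65 °C
Reagents that add atoms: none
Why: Stille coupling of a vinyl triflate with an α‑alkoxyvinylstannane proceeds with retention at both partners and joins C10 to C11.

**Step 8**
Reactants: 13 diene; 14 but‑3‑en‑2‑one
Product: 15 Diels–Alder adduct (C12/C14 epimers)
Conditions: toluene, BHT (cat.), 90 °C, sealed tube
Reagents that add atoms: none
Why: Diels–Alder reaction; the dienophile should add to the exo face of the bicyclic diene (anti to the ketal bridge), which sets C1 with H‑1 endo, and the 2‑ethoxy group directs the acetyl group to C14 ("para" orientation).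

**Step 9**
Reactants: 15 Diels–Alder adduct
Product: 17 diketone, via unequilibrated diketone mixture 16 (not isolated)
Conditions: 5 % aq. oxalic acid, THF, 0 °C; then K2CO3, MeOH, rt
Reagents that add atoms: water, O
Why: Enol ether hydrolysis (much faster than dioxolane hydrolysis) followed by base equilibration of the three enolisable centres: the exo‑cis ring fusion at C10, the C12 methyl cis to C10–C9 (2,6‑cis cyclohexanone) and the C14 acetyl trans to C1–C2 are the expected thermodynamic arrangement.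

**Step 10**
Reactants: 17 diketone
Product: 18 14‑isopropenyl 11‑ketone
Conditions: Ph3PCH3Br, KOt‑Bu, THF, 0 °C
Reagents that add atoms: methyltriphenylphosphonium bromide, C[P+](c1ccccc1)(c1ccccc1)c1ccccc1.[Br-]
Why: Wittig methylenation should be selective for the unhindered methyl ketone over the C11 ketone, which is branched at both α‑carbons.

**Step 11**
Reactants: 18 14‑isopropenyl 11‑ketone
Product: 19 11‑alcohol
Conditions: L‑Selectride, THF, −78 °C; then H2O
Reagents that add atoms: none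
Why: The bulky hydride should attack the ketone from the face carrying H‑10 and H‑12, giving the alcohol cis to the C12 methyl and to the C10–C9 bond.

**Step 12**
Reactants: 19 11‑alcohol
Product: 21 11,16‑diol, via bis(9‑BBN) adduct 20 (not isolated)
Conditions: 9‑BBN (3 equiv), THF, 0 °C → rt; then NaOH, H2O2
Reagents that add atoms: hydrogen peroxide, OO
Why: Hydroboration–oxidation of the 1,1‑disubstituted alkene; in the A(1,3)‑minimised conformer H‑14 eclipses the double bond and the borane adds anti to C1, which should give the 15R centre.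

**Step 13**
Reactants: 21 11,16‑diol (ketal)
Product: 22 7‑keto 11,16‑diol
Conditions: 1 M HCl, THF, 40 °C
Reagents that add atoms: water, O
Why: Acid hydrolysis of the dioxolane releases the C7 ketone before any acid‑labile silyl ether is present.

**Step 14**
Reactants: 22 7‑keto 11,16‑diol
Product: 23 11,16‑bis‑TBS ether
Conditions: TBSOTf, 2,6‑lutidine, CH2Cl2, −78 → −40 °C
Reagents that add atoms: tert‑butyldimethylsilyl triflate, CC(C)(C)[Si](C)(C)OS(=O)(=O)C(F)(F)F
Why: Silylation of both hydroxyls; the low temperature and the weak base avoid silyl enol ether formation at C7.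

**Step 15**
Reactants: 23 11,16‑bis‑TBS ether
Product: 24 C3=C7 trimethylsilyl enol ether
Conditions: TMSCl, NaI, Et3N, MeCN, 40 °C
Reagents that add atoms: chlorotrimethylsilane, C[Si](C)(C)Cl
Why: Equilibrating silylation should give the more substituted (tetrasubstituted) enol ether, so the methyl introduced in step 1 fixes the regiochemistry at C3.

**Step 16**
Reactants: 24 C3=C7 trimethylsilyl enol ether
Product: 26 aldol with quaternary C3, via lithium enolate 25 (not isolated)
Conditions: MeLi, THF, 0 °C; then CH3CHO, −78 °C; AcOH, −78 °C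
Reagents that add atoms: acetaldehyde, CC=O
Why: MeLi cleavage of the enol silane gives the regiodefined enolate, and the aldol addition should occur anti to the two‑carbon bridge (now carrying the cyclohexane), placing the 1‑hydroxyethyl group axial and the methyl equatorial; the carbinol configuration is irrelevant.

**Step 17**
Reactants: 26 aldol
Product: 27 3‑methyl‑3‑vinyl ketone
Conditions: Burgess reagent, toluene, 70 °C
Reagents that add atoms: none
Why: Syn‑elimination through the sulfamate ester; C3 is quaternary, so only the methyl hydrogens are available and the vinyl group is the sole alkene possible.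

**Step 18**
Reactants: 27 3‑methyl‑3‑vinyl ketone
Product: 28 seven‑membered lactone
Conditions: m‑CPBA, NaHCO3, CH2Cl2, 0 °C → rt
Reagents that add atoms: 3‑chloroperoxybenzoic acid, OOC(=O)c1cccc(Cl)c1
Why: Baeyer–Villiger oxidation; the quaternary allylic C3 migrates in preference to the C8 methylene and with retention, so oxygen is inserted between C3 and C7 and the six‑membered ring becomes the seven‑membered lactone.

**Step 19**
Reactants: 28 seven‑membered lactone
Product: 29 2‑methylene‑1,4‑dioxepane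
Conditions: Cp2TiMe2, toluene, 65 °C, dark
Reagents that add atoms: dimethyltitanocene, C[Ti](C)(C1C=CC=C1)C1C=CC=C1
Why: Titanium‑carbene methylenation of the lactone carbonyl under non‑acidic conditions gives the exocyclic enol ether (C6 is introduced here).

**Step 20**
Reactants: 29 2‑methylene‑1,4‑dioxepane
Product: 30 (3Z)‑oxonenone
Conditions: xylenes, i‑Pr2NEt (trace), 140 °C, sealed tube
Reagents that add atoms: none
Why: Thermal [3,3]‑sigmatropic (Claisen) rearrangement of the allyl vinyl ether C6=C7–O–C3–C4=C5 through a chair‑like transition state: the ring O–C3 bond breaks while C5–C6 forms, so the lactone‑derived oxygen leaves the ring as the C7 ketone and the seven‑membered 1,4‑dioxepane (O, C7, C8, C9, O, C2, C3) is enlarged by two atoms to the nine‑membered oxonane (O, C2–C9). The closest known reaction type is the Claisen ring expansion of 2‑methylene cyclic ethers that carry a vinyl group on the other α‑carbon, used for medium carbocycles and for the oxonene of eunicellane diterpenes. The nine‑membered ring is not closed by cyclisation but arises by ring enlargement, the new σ‑bond C5–C6 being formed suprafacially on both three‑atom fragments inside the existing bicycle. No stereocentre is created and that at C3 is lost; the only new stereo‑element, the C3=C4 double bond, must be Z because the C2–O–C9–C8 tether forces C2 into the pseudo‑axial position of the chair. The step needs the concerted shift to outrun ionisation or [1,3] shift of the tertiary allylic C3–O bond; this is secured by the axial vinyl group set in step 16, which points toward the exocyclic methylene and holds C5 within bonding distance of C6, and by base‑buffered, acid‑free conditions.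

**Step 21**
Reactants: 30 (3Z)‑oxonenone
Product: 31 7‑methylene diene
Conditions: Ph3PCH3Br, KOt‑Bu, THF, 0 °C → rt
Reagents that add atoms: methyltriphenylphosphonium bromide, C[P+](c1ccccc1)(c1ccccc1)c1ccccc1.[Br-]
Why: Wittig methylenation of the unhindered C7 ketone installs C19; no ester or other carbonyl is present.

**Step 22**
Reactants: 31 7‑methylene diene
Product: 32 16‑alcohol
Conditions: HF·pyridine, pyridine, THF, 0 °C
Reagents that add atoms: none
Why: Buffered fluoride should cleave the primary TBS ether selectively and leave the hindered secondary C11 silyl ether.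

**Step 23**
Reactants: 32 16‑alcohol
Product: 34 tetracyclic 4‑alcohol, via 3,4‑epoxy alcohol 33 (not isolated)
Conditions: DMDO (1.0 equiv), acetone/CH2Cl2, −40 °C; then CSA (0.1 equiv), 0 °C
Reagents that add atoms: dimethyldioxirane, CC1(C)OO1
Why: Electrophilic epoxidation should take the trisubstituted C3=C4 before the 1,1‑disubstituted C7 methylene, and from the face turned to the ring oxygen, because in the conformer with the C3 methyl eclipsing H‑2 the rear face is screened by the cyclohexane and the C14 side chain; acid then triggers 7‑exo‑tet opening by the C16 hydroxyl at the tertiary C3 with inversion, which closes the oxepane and leaves the epoxide oxygen as the C4 hydroxyl.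

**Step 24**
Reactants: 34 tetracyclic 4‑alcohol
Product: 35 4‑octanoate
Conditions: n‑C7H15COCl, pyridine, DMAP (cat.), CH2Cl2, 0 °C
Reagents that add atoms: octanoyl chloride, CCCCCCCC(Cl)=O
Why: Acylation of the only free hydroxyl.

**Step 25**
Reactants: 35 4‑octanoate
Product: 36 11‑alcohol
Conditions: HF·pyridine, THF, rt
Reagents that add atoms: none
Why: Fluoride cleavage of the remaining secondary TBS ether; the ester, the tertiary ether and the alkene are stable to these conditions.

**Step 26**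
Reactants: 36 11‑alcohol
Product: 37 11‑acetate 4‑octanoate
Conditions: Ac2O, pyridine, DMAP (cat.), CH2Cl2, 0 °C → rt
Reagents that add atoms: acetic anhydride, CC(=O)OC(C)=O
Why: Acetylation of the C11 hydroxyl.

**Step 27**
Reactants: 37 11‑acetate 4‑octanoate
Product: 38 6‑hydroxy compound (C6 epimers)
Conditions: SeO2 (0.5 equiv), t‑BuOOH, CH2Cl2, rt
Reagents that add atoms: selenium dioxide, O=[Se]=O; tert‑butyl hydroperoxide, CC(C)(C)OO
Why: Selenium dioxide allylic oxidation (ene reaction, then [2,3] shift) keeps the exocyclic methylene and should hydroxylate C6 in preference to C8, whose hydrogens are deactivated by the adjacent C9–O bond and more hindered; the C6 configuration is irrelevant.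

**Step 28**
Reactants: 38 6‑hydroxy compound
Product: 39 asbestinin 16
Conditions: Dess–Martin periodinane, NaHCO3, CH2Cl2, 0 °C
Reagents that add atoms: none
Why: Neutral Dess–Martin oxidation of the allylic alcohol gives the α‑methylene ketone without exposing the β‑acyloxy ketone to base.

**Compound list**
1 | 8‑oxabicyclo[3.2.1]oct‑6‑en‑3‑one (meso; carbonyl carbon = C7) | O=C3C[C@@H]2O[C@H](C3)C=C2 | starting material
2 | lithium enolate of 1 (C3=C7–OLi) | C3=C(O[Li])C[C@@H]2O[C@H]3C=C2 | intermediate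
3 | 3‑methyl ketone, methyl axial (C3 = α‑carbon on the C2 bridgehead) | C[C@@H]3C(=O)C[C@@H]2O[C@H]3C=C2 | intermediate
4 | C7 ethylene ketal of the 3‑methyl ketone, methyl equatorial | C[C@H]3C5(OCCO5)C[C@@H]2O[C@H]3C=C2 | intermediate
5 | C10‑exo bis(isopinocampheyl)borane adduct of 4 | C[C@H]3C5(OCCO5)C[C@@H]2O[C@H]3C[C@H]2B([C@H]1C[C@H]2C[C@@H]([C@@H]1C)C2(C)C)[C@H]1C[C@H]2C[C@@H]([C@@H]1C)C2(C)C | intermediate
6 | C10 exo‑alcohol (ketal) | C[C@H]3C5(OCCO5)C[C@@H]2O[C@H]3C[C@H]2O | intermediate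
7 | C10 ketone (ketal) | C[C@H]3C5(OCCO5)C[C@@H]2O[C@H]3CC2=O | intermediate
8 | potassium C1=C10 enolate of 7 | C[C@H]3C5(OCCO5)C[C@@H]2O[C@H]3C=C2O[K] | intermediate
9 | C10 enol triflate, C1=C10 (ketal) | C[C@H]3C5(OCCO5)C[C@@H]2O[C@H]3C=C2OS(=O)(=O)C(F)(F)F | intermediate
10 | (Z)‑1‑ethoxyprop‑1‑ene | C/C=C\OCC | starting material
11 | (Z)‑1‑ethoxy‑1‑lithioprop‑1‑ene | C/C=C(\OCC)[Li] | intermediate
12 | tributyl[(E)‑1‑ethoxyprop‑1‑en‑1‑yl]stannane (CH3 cis to OEt) | C/C=C(\OCC)[Sn](CCCC)(CCCC)CCCC | intermediate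
13 | diene C1=C10–C11(OEt)=C12H–CH3 on the ketal bicycle (CH3 cis to OEt) | C[C@H]3C5(OCCO5)C[C@@H]2O[C@H]3C=C2/C(OCC)=C/C | intermediate
14 | but‑3‑en‑2‑one | CC(=O)C=C | starting material
15 | Diels–Alder adduct: exo‑fused cyclohexene, C10=C11–OEt, 12‑methyl, 14‑acetyl, H‑1 endo (C12/C14 epimers) | C[C@H]3C5(OCCO5)C[C@@H]2O[C@H]3[C@H]4C(C(C)=O)CC(C)C(OCC)=C42 | intermediate
16 | 11‑oxo‑14‑acetyl tricycle before equilibration (C10/C12/C14 epimers) | C[C@H]3C5(OCCO5)C[C@@H]2O[C@H]3[C@H]4C(C(C)=O)CC(C)C(=O)C42 | intermediate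
17 | diketone: H‑10 cis to H‑1 (both endo), 12‑methyl cis to C10–C9, 14‑acetyl trans to C1–C2 | C[C@H]3C5(OCCO5)C[C@@H]2O[C@H]3[C@H]4[C@@H](C[C@@H](C)C(=O)[C@H]42)C(C)=O | intermediate
18 | 14‑isopropenyl 11‑ketone | C[C@H]3C5(OCCO5)C[C@@H]2O[C@H]3[C@H]4[C@@H](C[C@@H](C)C(=O)[C@H]42)C(C)=C | intermediate
19 | 11‑alcohol, OH cis to the 12‑methyl and to C10–C9 | C[C@H]3C5(OCCO5)C[C@@H]2O[C@H]3[C@H]4[C@@H](C[C@@H](C)[C@@H](O)[C@H]42)C(C)=C | intermediate
20 | bis(9‑BBN) adduct: C16–B and C11–O–B | C[C@H]3C5(OCCO5)C[C@@H]2O[C@H]3[C@H]4[C@@H](C[C@@H](C)[C@@H](OB6C7CCCC6CCC7)[C@H]42)[C@@H](C)CB6C7CCCC6CCC7 | intermediate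
21 | 11,16‑diol with the 15R methyl centre (ketal) | C[C@H]3C5(OCCO5)C[C@@H]2O[C@H]3[C@H]4[C@@H](C[C@@H](C)[C@@H](O)[C@H]42)[C@@H](C)CO | intermediate
22 | 7‑keto 11,16‑diol | C[C@H]3C(=O)C[C@@H]2O[C@H]3[C@H]4[C@@H](C[C@@H](C)[C@@H](O)[C@H]42)[C@@H](C)CO | intermediate
23 | 11,16‑bis‑TBS ether of 22 | C[C@H]3C(=O)C[C@@H]2O[C@H]3[C@H]4[C@@H](C[C@@H](C)[C@@H](O[Si](C)(C)C(C)(C)C)[C@H]42)[C@@H](C)CO[Si](C)(C)C(C)(C)C | intermediate
24 | C3=C7 trimethylsilyl enol ether | CC3=C(O[Si](C)(C)C)C[C@@H]2O[C@H]3[C@H]4[C@@H](C[C@@H](C)[C@@H](O[Si](C)(C)C(C)(C)C)[C@H]42)[C@@H](C)CO[Si](C)(C)C(C)(C)C | intermediate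
25 | lithium C3=C7 enolate | CC3=C(O[Li])C[C@@H]2O[C@H]3[C@H]4[C@@H](C[C@@H](C)[C@@H](O[Si](C)(C)C(C)(C)C)[C@H]42)[C@@H](C)CO[Si](C)(C)C(C)(C)C | intermediate
26 | aldol: quaternary C3 with axial 1‑hydroxyethyl and equatorial methyl (carbinol epimers) | CC(O)[C@]3(C)C(=O)C[C@@H]2O[C@H]3[C@H]4[C@@H](C[C@@H](C)[C@@H](O[Si](C)(C)C(C)(C)C)[C@H]42)[C@@H](C)CO[Si](C)(C)C(C)(C)C | intermediate
27 | 3‑methyl‑3‑vinyl 7‑ketone (vinyl axial) | C=C[C@]3(C)C(=O)C[C@@H]2O[C@H]3[C@H]4[C@@H](C[C@@H](C)[C@@H](O[Si](C)(C)C(C)(C)C)[C@H]42)[C@@H](C)CO[Si](C)(C)C(C)(C)C | intermediate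
28 | seven‑membered lactone C7(=O)–O–C3 (ring O, C7, C8, C9, O, C2, C3) | C=C[C@]3(C)OC(=O)C[C@@H]2O[C@H]3[C@H]4[C@@H](C[C@@H](C)[C@@H](O[Si](C)(C)C(C)(C)C)[C@H]42)[C@@H](C)CO[Si](C)(C)C(C)(C)C | intermediate
29 | 2‑methylene‑1,4‑dioxepane: C7(=C6H2)–O–C3(CH3)(vinyl) | C=C[C@]3(C)OC(=C)C[C@@H]2O[C@H]3[C@H]4[C@@H](C[C@@H](C)[C@@H](O[Si](C)(C)C(C)(C)C)[C@H]42)[C@@H](C)CO[Si](C)(C)C(C)(C)C | intermediate
30 | (3Z)‑oxonenone: nine‑membered ring O, C2–C9 with C7 ketone and C3(CH3)=C4 | C/C3=C/CCC(=O)C[C@@H]2O[C@H]3[C@H]4[C@@H](C[C@@H](C)[C@@H](O[Si](C)(C)C(C)(C)C)[C@H]42)[C@@H](C)CO[Si](C)(C)C(C)(C)C | intermediate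
31 | 7‑methylene (3Z)‑oxonene (diene) | C/C3=C/CCC(=C)C[C@@H]2O[C@H]3[C@H]4[C@@H](C[C@@H](C)[C@@H](O[Si](C)(C)C(C)(C)C)[C@H]42)[C@@H](C)CO[Si](C)(C)C(C)(C)C | intermediate
32 | 16‑alcohol of 31 (11‑OTBS) | C/C3=C/CCC(=C)C[C@@H]2O[C@H]3[C@H]4[C@@H](C[C@@H](C)[C@@H](O[Si](C)(C)C(C)(C)C)[C@H]42)[C@@H](C)CO | intermediate
33 | 3,4‑epoxy 16‑alcohol, epoxide oxygen anti to the C14 side chain | C[C@]35O[C@@H]5CCC(=C)C[C@@H]2O[C@H]3[C@H]4[C@@H](C[C@@H](C)[C@@H](O[Si](C)(C)C(C)(C)C)[C@H]42)[C@@H](C)CO | intermediate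
34 | tetracyclic 4‑alcohol (oxepane C3–O–C16 closed), 11‑OTBS, 7‑methylene | C=C1C[C@@H]2O[C@H]3[C@H]4[C@@H](C[C@@H](C)[C@@H](O[Si](C)(C)C(C)(C)C)[C@H]42)[C@@H](C)CO[C@@]3(C)[C@H](O)CC1 | intermediate
35 | 4‑octanoate of 34 | C=C1C[C@@H]2O[C@H]3[C@H]4[C@@H](C[C@@H](C)[C@@H](O[Si](C)(C)C(C)(C)C)[C@H]42)[C@@H](C)CO[C@@]3(C)[C@H](OC(=O)CCCCCCC)CC1 | intermediate
36 | 11‑alcohol 4‑octanoate | C=C1C[C@@H]2O[C@H]3[C@H]4[C@@H](C[C@@H](C)[C@@H](O)[C@H]42)[C@@H](C)CO[C@@]3(C)[C@H](OC(=O)CCCCCCC)CC1 | intermediate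
37 | 11‑acetate 4‑octanoate (6‑deoxo compound) | C=C1C[C@@H]2O[C@H]3[C@H]4[C@@H](C[C@@H](C)[C@@H](OC(C)=O)[C@H]42)[C@@H](C)CO[C@@]3(C)[C@H](OC(=O)CCCCCCC)CC1 | intermediate
38 | 6‑hydroxy compound (allylic alcohol, C6 epimers) | C=C1C[C@@H]2O[C@H]3[C@H]4[C@@H](C[C@@H](C)[C@@H](OC(C)=O)[C@H]42)[C@@H](C)CO[C@@]3(C)[C@H](OC(=O)CCCCCCC)CC1O | intermediate
39 | asbestinin 16 | C=C1C[C@@H]2O[C@H]3[C@H]4[C@@H](C[C@@H](C)[C@@H](OC(C)=O)[C@H]42)[C@@H](C)CO[C@@]3(C)[C@H](OC(=O)CCCCCCC)CC1=O | target

**Count**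
Total: 28 steps. Longest linear sequence: 27 steps (1–5 and 7–28); step 6 prepares the stannane.

**Steps most likely to fail**

1. Step 23 (epoxidation and oxepane closure). The oxidant may add to the rear face of C3=C4 (the face turned to the C14 side chain) or show poor facial selectivity. The epoxide oxygen then sits where the ether oxygen must go, and the C16 hydroxyl cannot open it with inversion at C3. Fallback, from 32 back to 35: the rear‑face epoxy alcohol F1 is opened by caesium octanoate (DMF, 80 °C) in an SN2 reaction at the secondary C4, giving the C4 octanoate with a free tertiary C3 alcohol, diol ester F2. Tf2O/2,6‑lutidine (CH2Cl2, −78 °C) converts the primary alcohol into the primary triflate F3, which the tertiary C3 hydroxyl displaces in a Williamson‑type 7‑exo‑tet closure to give 35. The two oxygens exchange roles, so both epoxide faces lead to the same C3/C4 configuration.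

2. Step 20 (Claisen ring expansion). At 140 °C the tertiary allylic C3–O bond may ionise, or undergo [1,3] shift or elimination, faster than the concerted shift, and the enol ether may be lost to adventitious acid. Fallback, from 29 back to 30: triisobutylaluminium (CH2Cl2, −78 → 0 °C) promotes the same bond reorganisation through an aluminium‑bound polar transition state at low temperature and reduces the resulting ketone in situ by β‑hydride transfer. The ring‑expanded C7 alcohol F4 is re‑oxidised with Dess–Martin periodinane to 30.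

3. Step 27 (allylic oxidation). Site selectivity between the two allylic methylenes (C6 and C8) may be poor, or over‑oxidation may occur, late in the route. Fallback, from 30 back to 39: the C6 oxygen is installed by enolate chemistry before methylenation.
   - KHMDS (THF, −78 °C) deprotonates 30 at the less hindered C6 to the potassium enolate F5, and the Davis oxaziridine gives the 6‑hydroxy ketone F6.
   - Wittig methylenation gives the allylic alcohol F7, and Dess–Martin oxidation the enone F8.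
   - HF·pyridine/pyridine frees the primary alcohol to give hydroxy enone F9.
   - DMDO gives the epoxy alcohol F10, which CSA closes in the same flask to the oxepane alcohol F11.
   - Octanoyl chloride/pyridine gives the octanoate F12, HF·pyridine the 11‑alcohol F13, and Ac2O/pyridine gives 39.

**Further compounds**
F1 | step 23 | rear‑face 3,4‑epoxy 16‑alcohol (C3/C4 epimer of 33) | C[C@@]35O[C@H]5CCC(=C)C[C@@H]2O[C@H]3[C@H]4[C@@H](C[C@@H](C)[C@@H](O[Si](C)(C)C(C)(C)C)[C@H]42)[C@@H](C)CO
F2 | step 23 | 3,16‑diol 4‑octanoate (11‑OTBS) | C[C@]3(O)[C@H](OC(=O)CCCCCCC)CCC(=C)C[C@@H]2O[C@H]3[C@H]4[C@@H](C[C@@H](C)[C@@H](O[Si](C)(C)C(C)(C)C)[C@H]42)[C@@H](C)CO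
F3 | step 23 | 16‑triflate of F2 | C[C@]3(O)[C@H](OC(=O)CCCCCCC)CCC(=C)C[C@@H]2O[C@H]3[C@H]4[C@@H](C[C@@H](C)[C@@H](O[Si](C)(C)C(C)(C)C)[C@H]42)[C@@H](C)COS(=O)(=O)C(F)(F)F
F4 | step 20 | (3Z)‑oxonen‑7‑ol (C7 epimers), bis‑TBS | C/C3=C/CCC(O)C[C@@H]2O[C@H]3[C@H]4[C@@H](C[C@@H](C)[C@@H](O[Si](C)(C)C(C)(C)C)[C@H]42)[C@@H](C)CO[Si](C)(C)C(C)(C)C
F5 | step 27 | potassium C6=C7 enolate of 30 | C/C3=C/CC=C(O[K])C[C@@H]2O[C@H]3[C@H]4[C@@H](C[C@@H](C)[C@@H](O[Si](C)(C)C(C)(C)C)[C@H]42)[C@@H](C)CO[Si](C)(C)C(C)(C)C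
F6 | step 27 | 6‑hydroxy 7‑ketone (C6 epimers), bis‑TBS | C/C3=C/CC(O)C(=O)C[C@@H]2O[C@H]3[C@H]4[C@@H](C[C@@H](C)[C@@H](O[Si](C)(C)C(C)(C)C)[C@H]42)[C@@H](C)CO[Si](C)(C)C(C)(C)C
F7 | step 27 | 6‑hydroxy 7‑methylene compound, bis‑TBS | C/C3=C/CC(O)C(=C)C[C@@H]2O[C@H]3[C@H]4[C@@H](C[C@@H](C)[C@@H](O[Si](C)(C)C(C)(C)C)[C@H]42)[C@@H](C)CO[Si](C)(C)C(C)(C)C
F8 | step 27 | 7‑methylene 6‑ketone (enone), bis‑TBS | C/C3=C/CC(=O)C(=C)C[C@@H]2O[C@H]3[C@H]4[C@@H](C[C@@H](C)[C@@H](O[Si](C)(C)C(C)(C)C)[C@H]42)[C@@H](C)CO[Si](C)(C)C(C)(C)C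
F9 | step 27 | 16‑hydroxy enone (11‑OTBS) | C/C3=C/CC(=O)C(=C)C[C@@H]2O[C@H]3[C@H]4[C@@H](C[C@@H](C)[C@@H](O[Si](C)(C)C(C)(C)C)[C@H]42)[C@@H](C)CO
F10 | step 27 | 3,4‑epoxy 16‑hydroxy enone | C[C@]35O[C@@H]5CC(=O)C(=C)C[C@@H]2O[C@H]3[C@H]4[C@@H](C[C@@H](C)[C@@H](O[Si](C)(C)C(C)(C)C)[C@H]42)[C@@H](C)CO
F11 | step 27 | tetracyclic 4‑hydroxy enone (11‑OTBS) | C=C1C[C@@H]2O[C@H]3[C@H]4[C@@H](C[C@@H](C)[C@@H](O[Si](C)(C)C(C)(C)C)[C@H]42)[C@@H](C)CO[C@@]3(C)[C@H](O)CC1=O
F12 | step 27 | 4‑octanoate enone (11‑OTBS) | C=C1C[C@@H]2O[C@H]3[C@H]4[C@@H](C[C@@H](C)[C@@H](O[Si](C)(C)C(C)(C)C)[C@H]42)[C@@H](C)CO[C@@]3(C)[C@H](OC(=O)CCCCCCC)CC1=O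
F13 | step 27 | 11‑hydroxy 4‑octanoate enone | C=C1C[C@@H]2O[C@H]3[C@H]4[C@@H](C[C@@H](C)[C@@H](O)[C@H]42)[C@@H](C)CO[C@@]3(C)[C@H](OC(=O)CCCCCCC)CC1=O
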